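## Structural features

The target is a (2S,3S)-2,3-dihydro-4H-furo[3,2-c]pyran-4-one. Dihydrofuran ring A (O1, C2, C3, C3a, C7a) is fused along C3a–C7a to 2-pyranone ring B (C3a, C4, O5, C6, C7, C7a). C2 carries the 3,4-dihydroxyphenyl ring D, C3 carries the 4-hydroxy-2-pyranone ring C through its C6', and C6 carries an (E)-4-hydroxystyryl arm ending in ring E. The only stereocentres, C2 and C3, are adjacent, and their substituents are trans on ring A. Trans is the thermodynamically preferred arrangement, so the absolute configuration rests on C2 once C3 can equilibrate. C3–H lies between two pyranone carbons and is β to O1, so a carbanion at C3 can epimerise or expel O1 from C2. The C2–O1 bond is a benzylic bond to a vinylogous carboxylate oxygen, and the catechol, the 4-hydroxypyranone and the styryl alkene are sensitive to oxidants and to base in air. The real difficulty is to set C2 absolutely and then carry the C2/C3 pair through the construction of ring C and of the styryl arm, both of which classically call for strong base. The key step exploits the fact that C3 bears a carbon at the carboxylic acid level (C6' of ring C) next to the aryl ether carbon C2. This is the pattern left when a 2-aryl-2,3-dihydropyran-4-one fused to ring B contracts by a 1,2-shift of the ring B carbon from the ketone carbon to C3, the ketone carbon leaving the ring as an ester.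

## Logic of the disconnections

19 to 18: only the three aryl O–acyl bonds are cut. The phenols must be masked by electron-withdrawing groups that survive trivalent iodine and strong acid, and one kind of group on all three phenols allows a single release. The forward step must be an acyl transfer that spares both lactones, the C2–O1 bond and the catechol, so it has to be run without oxygen.

18 to 17: the lactone O1'–C2' bond of ring C is cut. A 4-hydroxy-2-pyranone is the cyclised form of a 3,5-dioxo ester, so ring C becomes an open chain. The closure must take place without base, because C3–H is α to a ketone in 17.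

17 to 12 and 15: the C5'–C6' bond is cut. C6' is the carboxyl carbon on C3 in 12 and the four carbons C2'–C5' arrive in one piece from 15. The forward step must acylate the terminal carbon of 15 without any base that could enolise the activated acid at C3.

15 to 14 to 13: two O–Si bonds are cut in turn. This traces the neutral four-carbon nucleophile to a commercial β-keto ester; the forward steps are standard enol silylations.

12 to 8 and 10: the styryl C=C bond is cut. This removes ring E and the alkene and leaves a 6-methyl group on ring B, which is vinylogously acidic. The forward step must deprotonate that methyl group but not C3–H; the carboxylate of 8 provides this protection, and the dehydration must be acid-mediated.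

10 to 9: one aryl O–acyl bond is cut, to a commercial phenol.

8 to 7: the ester O–methyl link is cut. The ring contraction delivers the carboxyl carbon as a methyl ester. The forward step must cleave it in the presence of two aryl pivalates and a lactone without strong base.

7 to 5: the C3–C3a bond of ring A is cut and C3a is reconnected to the ester carbon. This restores a six-membered 2-aryl-2,3-dihydropyran-4-one and erases the C3 stereocentre, so that a single stereocentre is left. The forward step must make the ring B carbon migrate in preference to the C2 aryl group and must place the ester trans to that group.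

5 to 4: the O1–C2 bond is cut. A β-aryloxy ketone becomes an enone with a free vinylogous acid, and no stereocentre remains. The forward step must be an enantioselective 6-endo-trig oxa-Michael closure whose product does not re-open.

4 to 3 and 2: the enone C=C bond is cut. The whole acylpyranone comes from one commercial piece and the aryl part from an aldehyde. The forward condensation must occur at the acetyl methyl group only.

2 to 1: two aryl O–acyl bonds are cut, to a commercial catechol aldehyde.

## Other disconnections considered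

Alternative 1: The cut is O1–C2 of ring A. The tris-MOM ether A1 is traced to the donor–acceptor spirocyclopropane A2, in which C3a is the spiro carbon of a 6-styrylpyran-2,4-dione and C2 and C3 are the other two ring carbons. In the forward step Sc(OTf)3 would ionise the C3a–C2 bond and the ketone oxygen at C7a would capture the benzylic cation (Cloke–Wilson ring expansion), closing ring A and making ring B the aromatic 2-pyranone.
- In its favour: ring C, the styryl arm and every carbon are in place before ring A forms, so only acetal removal follows. No oxidant or strong protic acid is used, so acid-labile MOM groups can be carried.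
- Against it here: either carbonyl oxygen of the pyrandione can capture the cation, so the 4-pyranone isomer would compete. C2 passes through a cation, so the absolute configuration must come from an enantioselective cyclopropanation of an electron-rich, pyranonyl-substituted alkene, which cannot be assumed. The Lewis acid also meets three MOM ethers and a free acidic pyranone OH, and A2 may be too labile to handle.
- Comparison: in the chosen plan O1–C2 already exists when the ring contracts, so that regiochemical question does not arise, and C2 is set catalytically on the simple compound 4. Alternative 1 is equal in relative stereocontrol (trans under thermodynamic control in both) and better in convergence and in the steps after the key step. It is weaker in the accessibility of its precursor.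

Alternative 2: The cut is C2–C3. The ethyl ester A3 is traced to the pyranonyl diazoacetate A4, a 4-O-benzyl ether. In the forward step Rh2(PTTL)4 (the enantiomer that delivers the 2S configuration of A3), a chiral dirhodium tetracarboxylate of divalent rhodium, would generate a carbenoid at C3 that inserts into a benzylic C–H bond of the ether (1,5-insertion), closing ring A.
- In its favour: enantioselective insertions of this type into benzylic ether C–H bonds are well established for aryl diazoacetates. The styryl arm is present beforehand, and the absence of acid and oxidant allows MOM ethers.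
- Against it here: such insertions usually give the 2,3-cis product under kinetic control, so a base epimerisation at C3 would have to follow. The carbenoid is flanked by a lactone carbonyl and could also attack the styryl alkene or the electron-rich arenes. O-benzylation of the 4-hydroxypyranone competes with C-alkylation, and a diazo compound must be handled.
- Comparison: after the key step A3 stands where 7 stands, because the ester still has to be grown into ring C, and MOM ethers are less comfortable than pivalates with acid chloride chemistry. Alternative 2 is probably better in the reliability of the enantioselective step and equal in the downstream work. It is weaker in relative configuration and in the number of competing carbenoid pathways.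

Alternative 3: The cut is O1–C7a. The N-methoxy-N-methyl amide A5 is traced to the syn-aldol adduct A6, whose C2 hydroxyl adds to C7a of a 4-methoxy-2-pyranone and expels methoxide (addition–elimination, 5-exo-trig).
- In its favour: an auxiliary-controlled syn-aldol addition sets both stereocentres with predictable absolute sense, and syn maps onto trans in ring A. The styryl arm is in place early, and the amide is directly an acyl donor for ring C, so no ester cleavage is needed.
- Against it here: the enolate is a hindered, doubly ortho-substituted pyranonylacetyl unit. The adduct A6 can undergo retro-aldol cleavage or C3 epimerisation under the basic closure. The C2 alkoxide can also attack the lactone carbonyl C4 (likewise a five-membered closure), and the auxiliary must be attached, used and exchanged stoichiometrically.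
- Comparison: the chosen plan needs one catalytic asymmetric step and no auxiliary, and its ring A arises from an existing ring, so no competition between two electrophilic carbons occurs. Alternative 3 is better in predictability of the absolute configuration and in the acyl donor it delivers, and about equal or longer in step count.

Key step: step 4

Assumption: the sense of induction of the cinchona thiourea in step 3 cannot be predicted with certainty for this vinylogous acid; the quinidine-derived catalyst is written, and its quinine-derived pseudoenantiomer would be used if it favoured the (R)-product.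

Remark: compound 5 is named as a pyrano[4,3-b]pyran, the systematic fusion name of its ring system. The carbon that migrates in step 4 is C4a of 5 and becomes C3a of 7.

## Route

Step 1
Reactants: 1 3,4-dihydroxybenzaldehyde
Product: 2 3,4-bis(pivaloyloxy)benzaldehyde
Conditions: PivCl (2.3 equiv), Et3N (3 equiv), DMAP (5 mol %), CH2Cl2, 0 → 23 °C
Reagents that add atoms: pivaloyl chloride, CC(C)(C)C(Cl)=O
Why: DMAP-catalysed O-acylation of both phenols; the pivalates are hindered, acid-stable and electron-withdrawing, which is what the later oxidation step requires of ring D.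

Step 2
Reactants: 3 dehydroacetic acid; 2 3,4-bis(pivaloyloxy)benzaldehyde
Product: 4 3-[(2E)-3-[3,4-bis(pivaloyloxy)phenyl]prop-2-enoyl]-4-hydroxy-6-methyl-2H-pyran-2-one
Conditions: piperidine (0.2 equiv), CHCl3, 4 Å molecular sieves, reflux
Reagents that add atoms: none
Why: Amine-catalysed aldol condensation (Claisen–Schmidt type) at the acetyl methyl group, the position activated by the chelated β-dicarbonyl unit, while the 6-methyl group is inert under these conditions; dehydration gives the conjugated E-enone, and the amine is largely held as its salt with the acidic enol, which spares the pivalates.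

Step 3
Reactants: 4 3-[(2E)-3-[3,4-bis(pivaloyloxy)phenyl]prop-2-enoyl]-4-hydroxy-6-methyl-2H-pyran-2-one
Product: 5 (2S)-2-[3,4-bis(pivaloyloxy)phenyl]-7-methyl-2,3-dihydro-4H,5H-pyrano[4,3-b]pyran-4,5-dione
Conditions: N-[3,5-bis(trifluoromethyl)phenyl]-N'-(9-deoxy-epi-quinidin-9-yl)thiourea (10 mol %), PhMe, 0 °C
Reagents that add atoms: none
Why: Bifunctional catalysis of an intramolecular oxa-Michael addition of the type known for 2'-hydroxychalcones: the quinuclidine takes the proton of the acidic pyranone OH, the thiourea binds the enone carbonyl, and the pyranone oxygen adds to the β-carbon in a 6-endo-trig closure. The chiral ion pair differentiates the enone faces and should set C2 as S; low temperature and a non-polar solvent limit retro-addition.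

Step 4
Reactants: 5 (2S)-2-[3,4-bis(pivaloyloxy)phenyl]-7-methyl-2,3-dihydro-4H,5H-pyrano[4,3-b]pyran-4,5-dione
Product: 7 methyl (2S,3S)-2-[3,4-bis(pivaloyloxy)phenyl]-6-methyl-4-oxo-2,3-dihydro-4H-furo[3,2-c]pyran-3-carboxylate (2,3-trans), via methyl enol ether 6 (not isolated)
Conditions: PhI(OAc)2 (1.3 equiv), conc. H2SO4 (2 equiv), HC(OMe)3, 0 → 23 °C
Reagents that add atoms: trimethyl orthoformate, COC(OC)OC
Why: Acid and the orthoformate turn the C4 ketone into methyl enol ether 6 (C3=C4), electrophilic trivalent iodine then adds to C3 on the face away from the C2 aryl group, and methanol caps C4 to give a 2,3-trans C3-iodanyl dimethyl ketal. In the diequatorial half-chair the C3–I bond is antiperiplanar to the ring bond C4–C4a, so loss of PhI is assisted by a 1,2-shift of C4a (the nucleophilic carbon of the 4-alkoxy-2-pyranone) from C4 to C3 with inversion at C3, and the dimethoxycarbenium ion left behind collapses to the methyl ester. The closest known reaction type is the oxidative ring contraction of flavanones to trans methyl 2-aryl-2,3-dihydrobenzofuran-3-carboxylates with PhI(OAc)2 or Tl(NO3)3 in trimethyl orthoformate, a semipinacol-type shift of an α-iodanyl ketal. Ring A is therefore closed not by an exo or endo cyclisation but by contraction of the six-membered ring, the C3–C3a bond forming through a bridged three-membered transition state. The C2 stereocentre is not touched and stays S, while the new C3 stereocentre is controlled by C2, because iodine anti to the aryl group followed by inversion leaves the ester trans, which is also the thermodynamic epimer. The selectivity needed is migration of C4a instead of a C2-to-C3 aryl shift or simple dehydrogenation; it is secured by the electron-poor bis(pivaloyloxy)phenyl group, by the O1 lone pair being tied up in the vinylogous carbonate so that a C2 cation is poorly stabilised, and by the push of the two ketal oxygen atoms on the C4–C4a bond.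

Step 5
Reactants: 7 methyl (2S,3S)-2-[3,4-bis(pivaloyloxy)phenyl]-6-methyl-4-oxo-2,3-dihydro-4H-furo[3,2-c]pyran-3-carboxylate
Product: 8 (2S,3S)-2-[3,4-bis(pivaloyloxy)phenyl]-6-methyl-4-oxo-2,3-dihydro-4H-furo[3,2-c]pyran-3-carboxylic acid
Conditions: Me3SnOH (4 equiv), ClCH2CH2Cl, 70 °C; then 5% aq. HCl wash
Reagents that add atoms: trimethyltin hydroxide, C[Sn](C)(C)O
Why: Me3SnOH cleaves unhindered methyl esters by mild acyl–oxygen hydrolysis in a non-basic medium, so the hindered aryl pivalates, the lactone and the C3–H/C2–O1 array should be left alone; any C3 epimerisation would converge on the favoured trans acid.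

Step 6
Reactants: 9 4-hydroxybenzaldehyde
Product: 10 4-(pivaloyloxy)benzaldehyde
Conditions: PivCl (1.2 equiv), Et3N (1.5 equiv), DMAP (5 mol %), CH2Cl2, 0 → 23 °C
Reagents that add atoms: pivaloyl chloride, CC(C)(C)C(Cl)=O
Why: DMAP-catalysed O-acylation; the same protecting group as on ring D allows one final deprotection and keeps the aldehyde electrophilic.

Step 7
Reactants: 8 (2S,3S)-2-[3,4-bis(pivaloyloxy)phenyl]-6-methyl-4-oxo-2,3-dihydro-4H-furo[3,2-c]pyran-3-carboxylic acid; 10 4-(pivaloyloxy)benzaldehyde
Product: 12 (2S,3S)-2-[3,4-bis(pivaloyloxy)phenyl]-4-oxo-6-[(E)-2-[4-(pivaloyloxy)phenyl]ethenyl]-2,3-dihydro-4H-furo[3,2-c]pyran-3-carboxylic acid, via hydroxy acid 11 (not isolated)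
Conditions: LiN(SiMe3)2 (2.3 equiv), THF, −78 °C; 10 (1.3 equiv), −78 → −40 °C; AcOH; then TsOH·H2O (0.2 equiv), PhMe, 80 °C
Reagents that add atoms: none
Why: The first equivalent of base forms the lithium carboxylate, which makes C3–H non-acidic and blocks β-elimination of O1, and the second deprotonates the vinylogous 6-methyl group, whose dienolate adds through its exocyclic carbon to the aldehyde (vinylogous aldol addition). Acid-catalysed dehydration of benzylic alcohol 11 then gives the conjugated E-alkene under thermodynamic control with no base present.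

Step 8
Reactants: 13 tert-butyl acetoacetate
Product: 14 tert-butyl 3-(trimethylsilyloxy)but-2-enoate (E/Z mixture)
Conditions: Me3SiCl (1.2 equiv), Et3N (1.3 equiv), hexane, 23 °C
Reagents that add atoms: chlorotrimethylsilane, C[Si](C)(C)Cl
Why: O-silylation of the enolised β-keto ester under amine base, a standard silyl enol ether formation.

Step 9
Reactants: 14 tert-butyl 3-(trimethylsilyloxy)but-2-enoate
Product: 15 1-tert-butoxy-1,3-bis(trimethylsilyloxy)buta-1,3-diene
Conditions: LiN(iPr)2 (1.1 equiv), THF, −78 °C; Me3SiCl (1.2 equiv), −78 → 0 °C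
Reagents that add atoms: chlorotrimethylsilane, C[Si](C)(C)Cl
Why: Deprotonation of the γ-methyl group gives the ester dienolate, which is silylated on oxygen to the 1,3-bis(silyl enol ether), a neutral equivalent of the acetoacetate dianion.

Step 10
Reactants: 12 (2S,3S)-2-[3,4-bis(pivaloyloxy)phenyl]-4-oxo-6-[(E)-2-[4-(pivaloyloxy)phenyl]ethenyl]-2,3-dihydro-4H-furo[3,2-c]pyran-3-carboxylic acid; 15 1-tert-butoxy-1,3-bis(trimethylsilyloxy)buta-1,3-diene
Product: 17 tert-butyl 5-[(2S,3S)-2-[3,4-bis(pivaloyloxy)phenyl]-4-oxo-6-[(E)-2-[4-(pivaloyloxy)phenyl]ethenyl]-2,3-dihydro-4H-furo[3,2-c]pyran-3-yl]-3,5-dioxopentanoate, via acid chloride 16 (not isolated)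
Conditions: Me2C=C(Cl)NMe2 (1.2 equiv), CH2Cl2, 0 °C; then 15 (2.0 equiv), −78 → 20 °C; aq. NH4Cl
Reagents that add atoms: none
Why: The chloroenamine gives acid chloride 16 under neutral conditions, so no ketene forms from the acidic C3–H, and the electron-rich bis(silyl enol ether) is C-acylated at its terminal carbon without added base (Mukaiyama-type acylation), giving the 3,5-dioxo ester after aqueous work-up. C3 is never deprotonated, so the trans configuration should persist.

Step 11
Reactants: 17 tert-butyl 5-[(2S,3S)-2-[3,4-bis(pivaloyloxy)phenyl]-4-oxo-6-[(E)-2-[4-(pivaloyloxy)phenyl]ethenyl]-2,3-dihydro-4H-furo[3,2-c]pyran-3-yl]-3,5-dioxopentanoate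
Product: 18 (2S,3S)-2-[3,4-bis(pivaloyloxy)phenyl]-3-(4-hydroxy-2-oxo-2H-pyran-6-yl)-6-[(E)-2-[4-(pivaloyloxy)phenyl]ethenyl]-2,3-dihydro-4H-furo[3,2-c]pyran-4-one
Conditions: PhMe, 110 °C
Reagents that add atoms: none
Why: Thermolysis of the tert-butyl β-keto ester expels tert-butanol and gives an acylketene, which is captured intramolecularly by the oxygen of the 5-keto (enol) group to close ring C as the 4-hydroxy-2-pyranone; the medium is neutral, so C3–H and the pivalates are not at risk.

Step 12
Reactants: 18 (2S,3S)-2-[3,4-bis(pivaloyloxy)phenyl]-3-(4-hydroxy-2-oxo-2H-pyran-6-yl)-6-[(E)-2-[4-(pivaloyloxy)phenyl]ethenyl]-2,3-dihydro-4H-furo[3,2-c]pyran-4-one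
Product: 19 (2S,3S)-2-(3,4-dihydroxyphenyl)-3-(4-hydroxy-2-oxo-2H-pyran-6-yl)-6-[(E)-2-(4-hydroxyphenyl)ethenyl]-2,3-dihydro-4H-furo[3,2-c]pyran-4-one
Conditions: K2CO3 (5 equiv), degassed MeOH, Ar, 0 → 23 °C; then aq. HCl to pH 3
Reagents that add atoms: none
Why: Base-mediated transesterification of the three aryl pivalates to methanol; ring C is present as its unreactive anion, which also keeps C3–H non-acidic, and exclusion of oxygen protects the catecholate until acidification.

## Compound list

1 | 3,4-dihydroxybenzaldehyde | O=Cc1ccc(O)c(O)c1 | starting material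
2 | 3,4-bis(pivaloyloxy)benzaldehyde | CC(C)(C)C(=O)Oc1ccc(C=O)cc1OC(=O)C(C)(C)C | intermediate
3 | dehydroacetic acid | CC(=O)c1c(O)cc(C)oc1=O | starting material
4 | 3-[(2E)-3-[3,4-bis(pivaloyloxy)phenyl]prop-2-enoyl]-4-hydroxy-6-methyl-2H-pyran-2-one | Cc1cc(O)c(C(=O)/C=C/c2ccc(OC(=O)C(C)(C)C)c(OC(=O)C(C)(C)C)c2)c(=O)o1 | intermediate
5 | (2S)-2-[3,4-bis(pivaloyloxy)phenyl]-7-methyl-2,3-dihydro-4H,5H-pyrano[4,3-b]pyran-4,5-dione | Cc1cc2O[C@H](c3ccc(OC(=O)C(C)(C)C)c(OC(=O)C(C)(C)C)c3)CC(=O)c2c(=O)o1 | intermediate
6 | (2S)-2-[3,4-bis(pivaloyloxy)phenyl]-4-methoxy-7-methyl-2H,5H-pyrano[4,3-b]pyran-5-one | Cc1cc2O[C@H](c3ccc(OC(=O)C(C)(C)C)c(OC(=O)C(C)(C)C)c3)C=C(OC)c2c(=O)o1 | intermediate (not isolated)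
7 | methyl (2S,3S)-2-[3,4-bis(pivaloyloxy)phenyl]-6-methyl-4-oxo-2,3-dihydro-4H-furo[3,2-c]pyran-3-carboxylate | COC(=O)[C@H]1c2c(cc(C)oc2=O)O[C@@H]1c1ccc(OC(=O)C(C)(C)C)c(OC(=O)C(C)(C)C)c1 | intermediate
8 | (2S,3S)-2-[3,4-bis(pivaloyloxy)phenyl]-6-methyl-4-oxo-2,3-dihydro-4H-furo[3,2-c]pyran-3-carboxylic acid | OC(=O)[C@H]1c2c(cc(C)oc2=O)O[C@@H]1c1ccc(OC(=O)C(C)(C)C)c(OC(=O)C(C)(C)C)c1 | intermediate
9 | 4-hydroxybenzaldehyde | O=Cc1ccc(O)cc1 | starting material
10 | 4-(pivaloyloxy)benzaldehyde | CC(C)(C)C(=O)Oc1ccc(C=O)cc1 | intermediate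
11 | (2S,3S)-2-[3,4-bis(pivaloyloxy)phenyl]-6-[2-hydroxy-2-[4-(pivaloyloxy)phenyl]ethyl]-4-oxo-2,3-dihydro-4H-furo[3,2-c]pyran-3-carboxylic acid (both carbinol epimers) | OC(=O)[C@H]1c2c(cc(CC(O)c3ccc(OC(=O)C(C)(C)C)cc3)oc2=O)O[C@@H]1c1ccc(OC(=O)C(C)(C)C)c(OC(=O)C(C)(C)C)c1 | intermediate (not isolated)
12 | (2S,3S)-2-[3,4-bis(pivaloyloxy)phenyl]-4-oxo-6-[(E)-2-[4-(pivaloyloxy)phenyl]ethenyl]-2,3-dihydro-4H-furo[3,2-c]pyran-3-carboxylic acid | OC(=O)[C@H]1c2c(cc(/C=C/c3ccc(OC(=O)C(C)(C)C)cc3)oc2=O)O[C@@H]1c1ccc(OC(=O)C(C)(C)C)c(OC(=O)C(C)(C)C)c1 | intermediate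
13 | tert-butyl acetoacetate | CC(=O)CC(=O)OC(C)(C)C | starting material
14 | tert-butyl 3-(trimethylsilyloxy)but-2-enoate (E/Z mixture) | CC(=CC(=O)OC(C)(C)C)O[Si](C)(C)C | intermediate
15 | 1-tert-butoxy-1,3-bis(trimethylsilyloxy)buta-1,3-diene | C=C(O[Si](C)(C)C)C=C(OC(C)(C)C)O[Si](C)(C)C | intermediate
16 | (2S,3S)-2-[3,4-bis(pivaloyloxy)phenyl]-4-oxo-6-[(E)-2-[4-(pivaloyloxy)phenyl]ethenyl]-2,3-dihydro-4H-furo[3,2-c]pyran-3-carbonyl chloride | ClC(=O)[C@H]1c2c(cc(/C=C/c3ccc(OC(=O)C(C)(C)C)cc3)oc2=O)O[C@@H]1c1ccc(OC(=O)C(C)(C)C)c(OC(=O)C(C)(C)C)c1 | intermediate (not isolated)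
17 | tert-butyl 5-[(2S,3S)-2-[3,4-bis(pivaloyloxy)phenyl]-4-oxo-6-[(E)-2-[4-(pivaloyloxy)phenyl]ethenyl]-2,3-dihydro-4H-furo[3,2-c]pyran-3-yl]-3,5-dioxopentanoate | CC(C)(C)OC(=O)CC(=O)CC(=O)[C@H]1c2c(cc(/C=C/c3ccc(OC(=O)C(C)(C)C)cc3)oc2=O)O[C@@H]1c1ccc(OC(=O)C(C)(C)C)c(OC(=O)C(C)(C)C)c1 | intermediate
18 | (2S,3S)-2-[3,4-bis(pivaloyloxy)phenyl]-3-(4-hydroxy-2-oxo-2H-pyran-6-yl)-6-[(E)-2-[4-(pivaloyloxy)phenyl]ethenyl]-2,3-dihydro-4H-furo[3,2-c]pyran-4-one | O=c1cc(O)cc([C@H]2c3c(cc(/C=C/c4ccc(OC(=O)C(C)(C)C)cc4)oc3=O)O[C@@H]2c2ccc(OC(=O)C(C)(C)C)c(OC(=O)C(C)(C)C)c2)o1 | intermediate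
19 | (2S,3S)-2-(3,4-dihydroxyphenyl)-3-(4-hydroxy-2-oxo-2H-pyran-6-yl)-6-[(E)-2-(4-hydroxyphenyl)ethenyl]-2,3-dihydro-4H-furo[3,2-c]pyran-4-one | O=c1cc(O)cc([C@H]2c3c(cc(/C=C/c4ccc(O)cc4)oc3=O)O[C@@H]2c2ccc(O)c(O)c2)o1 | target

## Step count and least certain steps

Total step count: 12. Longest linear sequence: 9 steps (steps 1, 2, 3, 4, 5, 7, 10, 11, 12).

**Step 4 (key step).** The most likely failure is diversion of the C3-iodanyl ketal: loss of a proton to give the dehydrogenated (flavone-type) pyranone, a C2-to-C3 aryl shift, or attack of the oxidant on the pyranone C8 position. Acid-promoted re-opening of ring closure at O1–C2 before ketalisation would also erode the configuration of C2.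
Fallback, from 5 back to 7: the oxidation and the shift are separated. CuBr2 in EtOAc–CHCl3 at reflux should brominate C3 of 5 to the 2,3-trans bromo ketone (2R,3R)-2-[3,4-bis(pivaloyloxy)phenyl]-3-bromo-7-methyl-2,3-dihydro-4H,5H-pyrano[4,3-b]pyran-4,5-dione F1. In HC(OMe)3/MeOH with TsOH this forms its dimethyl ketal F2. AgBF4 then abstracts bromide, the equatorial C–Br bond being anti to C4–C4a, so that the same 1,2-shift gives 7. This is the silver-assisted rearrangement of α-halo ketals to esters, a known reaction type, and it needs no trivalent iodine.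

**Step 3.** Incomplete facial discrimination, slow closure, or retro-oxa-Michael equilibration during the reaction or on silica would lower the enantiomeric purity. Closure through the lactone carbonyl oxygen of the tautomer would give the isomeric 4-pyranone.
Fallback, from 4 back to 5: catalytic Et3N in CH2Cl2 should give the racemic 2-[3,4-bis(pivaloyloxy)phenyl]-7-methyl-2,3-dihydro-4H,5H-pyrano[4,3-b]pyran-4,5-dione F3. This is resolved by preparative chromatography on a chiral stationary phase to give 5, and the unwanted antipode is returned to 4 by base-mediated ring opening.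

**Step 7.** Incomplete formation or poor solubility of the carboxylate dienolate, addition of the amide base to an aryl pivalate, or sluggish acid-catalysed dehydration could stall the olefination.
Fallback, from 7 and 10 back to 12: the olefination is done at the ester stage. LiN(iPr)2 (2.2 equiv) at −78 °C followed by 10 should give the hydroxy ester, methyl 2-[3,4-bis(pivaloyloxy)phenyl]-6-[2-hydroxy-2-[4-(pivaloyloxy)phenyl]ethyl]-4-oxo-2,3-dihydro-4H-furo[3,2-c]pyran-3-carboxylate F4. MsCl/Et3N and then DBU eliminate by the E1cB path and re-equilibrate C3 to trans, giving methyl (2S,3S)-2-[3,4-bis(pivaloyloxy)phenyl]-4-oxo-6-[(E)-2-[4-(pivaloyloxy)phenyl]ethenyl]-2,3-dihydro-4H-furo[3,2-c]pyran-3-carboxylate F5. Me3SnOH as in step 5 then gives 12.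

**Step 10.** Acylation at the central carbon or at oxygen of the diene, or hydrolysis of the acid chloride before it reacts, would lower the yield of the triketide chain.
Fallback, from 12 and 13 back to 17: 1,1'-carbonyldiimidazole converts 12 into the acyl imidazolide, (2S,3S)-2-[3,4-bis(pivaloyloxy)phenyl]-3-(imidazole-1-carbonyl)-6-[(E)-2-[4-(pivaloyloxy)phenyl]ethenyl]-2,3-dihydro-4H-furo[3,2-c]pyran-4-one F6. F6 is added to the dianion of 13 (NaH, then n-BuLi, THF, −20 °C), which is acylated at its terminal carbon to give 17. The dianion may deprotonate C3–H, so the product would be re-equilibrated to trans if needed.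

**Step 5.** Competing loss of an aryl pivalate by the tin hydroxide would give mixtures of phenols.
Fallback, from 7 back to 8: LiI in EtOAc at reflux removes the methyl group by SN2 attack at the O–CH3 carbon, an alkyl–oxygen cleavage that cannot touch the pivalates, and acidification gives 8. This fallback makes no new compound (F0).

**Step 12.** Air oxidation of the catecholate, slow cleavage of the hindered esters, or base-induced opening at C2–O1 could degrade the product.
Fallback, from 18 back to 19: acid-catalysed transesterification with anhydrous HCl in MeOH (from AcCl) at 45 °C forms no phenoxide at any stage. This fallback makes no new compound (F0).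

## Further compounds

F1 | step 4 | (2R,3R)-2-[3,4-bis(pivaloyloxy)phenyl]-3-bromo-7-methyl-2,3-dihydro-4H,5H-pyrano[4,3-b]pyran-4,5-dione (2,3-trans) | Cc1cc2O[C@H](c3ccc(OC(=O)C(C)(C)C)c(OC(=O)C(C)(C)C)c3)[C@@H](Br)C(=O)c2c(=O)o1
F2 | step 4 | (2R,3R)-2-[3,4-bis(pivaloyloxy)phenyl]-3-bromo-4,4-dimethoxy-7-methyl-3,4-dihydro-2H,5H-pyrano[4,3-b]pyran-5-one | Cc1cc2O[C@H](c3ccc(OC(=O)C(C)(C)C)c(OC(=O)C(C)(C)C)c3)[C@@H](Br)C(OC)(OC)c2c(=O)o1
F3 | step 3 | racemic 2-[3,4-bis(pivaloyloxy)phenyl]-7-methyl-2,3-dihydro-4H,5H-pyrano[4,3-b]pyran-4,5-dione | Cc1cc2OC(c3ccc(OC(=O)C(C)(C)C)c(OC(=O)C(C)(C)C)c3)CC(=O)c2c(=O)o1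
F4 | step 7 | methyl (2S)-2-[3,4-bis(pivaloyloxy)phenyl]-6-[2-hydroxy-2-[4-(pivaloyloxy)phenyl]ethyl]-4-oxo-2,3-dihydro-4H-furo[3,2-c]pyran-3-carboxylate (C3 and carbinol epimers) | COC(=O)C1c2c(cc(CC(O)c3ccc(OC(=O)C(C)(C)C)cc3)oc2=O)O[C@@H]1c1ccc(OC(=O)C(C)(C)C)c(OC(=O)C(C)(C)C)c1
F5 | step 7 | methyl (2S,3S)-2-[3,4-bis(pivaloyloxy)phenyl]-4-oxo-6-[(E)-2-[4-(pivaloyloxy)phenyl]ethenyl]-2,3-dihydro-4H-furo[3,2-c]pyran-3-carboxylate | COC(=O)[C@H]1c2c(cc(/C=C/c3ccc(OC(=O)C(C)(C)C)cc3)oc2=O)O[C@@H]1c1ccc(OC(=O)C(C)(C)C)c(OC(=O)C(C)(C)C)c1
F6 | step 10 | (2S,3S)-2-[3,4-bis(pivaloyloxy)phenyl]-3-(imidazole-1-carbonyl)-6-[(E)-2-[4-(pivaloyloxy)phenyl]ethenyl]-2,3-dihydro-4H-furo[3,2-c]pyran-4-one | O=C(n1ccnc1)[C@H]1c2c(cc(/C=C/c3ccc(OC(=O)C(C)(C)C)cc3)oc2=O)O[C@@H]1c1ccc(OC(=O)C(C)(C)C)c(OC(=O)C(C)(C)C)c1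
F0 | step 5 | none | none
F0 | step 12 | none | none
A1 | alternative 1 | (2S,3S)-2-[3,4-bis(methoxymethoxy)phenyl]-3-(4-hydroxy-2-oxo-2H-pyran-6-yl)-6-[(E)-2-[4-(methoxymethoxy)phenyl]ethenyl]-2,3-dihydro-4H-furo[3,2-c]pyran-4-one | O=c1cc(O)cc([C@H]2c3c(cc(/C=C/c4ccc(OCOC)cc4)oc3=O)O[C@@H]2c2ccc(OCOC)c(OCOC)c2)o1
A2 | alternative 1 | 1-[3,4-bis(methoxymethoxy)phenyl]-2-(4-hydroxy-2-oxo-2H-pyran-6-yl)-6-[(E)-2-[4-(methoxymethoxy)phenyl]ethenyl]-5-oxaspiro[2.5]oct-6-ene-4,8-dione (1,2-trans, C2 as in A1, spiro carbon either way) | O=c1cc(O)cc([C@H]2C3(C(=O)C=C(/C=C/c4ccc(OCOC)cc4)OC3=O)[C@@H]2c5ccc(OCOC)c(OCOC)c5)o1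
A3 | alternative 2 | ethyl (2S,3S)-2-[3,4-bis(methoxymethoxy)phenyl]-6-[(E)-2-[4-(methoxymethoxy)phenyl]ethenyl]-4-oxo-2,3-dihydro-4H-furo[3,2-c]pyran-3-carboxylate | CCOC(=O)[C@H]1c2c(cc(/C=C/c3ccc(OCOC)cc3)oc2=O)O[C@@H]1c1ccc(OCOC)c(OCOC)c1
A4 | alternative 2 | ethyl 2-diazo-2-[4-[[3,4-bis(methoxymethoxy)phenyl]methoxy]-6-[(E)-2-[4-(methoxymethoxy)phenyl]ethenyl]-2-oxo-2H-pyran-3-yl]acetate | CCOC(=O)C(=[N+]=[N-])c1c(OCc2ccc(OCOC)c(OCOC)c2)cc(/C=C/c2ccc(OCOC)cc2)oc1=O
A5 | alternative 3 | (2S,3S)-2-[3,4-bis(methoxymethoxy)phenyl]-N-methoxy-6-[(E)-2-[4-(methoxymethoxy)phenyl]ethenyl]-N-methyl-4-oxo-2,3-dihydro-4H-furo[3,2-c]pyran-3-carboxamide | CON(C)C(=O)[C@H]1c2c(cc(/C=C/c3ccc(OCOC)cc3)oc2=O)O[C@@H]1c1ccc(OCOC)c(OCOC)c1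
A6 | alternative 3 | 2,3-syn 3-[3,4-bis(methoxymethoxy)phenyl]-3-hydroxy-N-methoxy-2-[4-methoxy-6-[(E)-2-[4-(methoxymethoxy)phenyl]ethenyl]-2-oxo-2H-pyran-3-yl]-N-methylpropanamide, configured as A5 | CON(C)C(=O)[C@H]([C@H](O)c1ccc(OCOC)c(OCOC)c1)c1c(OC)cc(/C=C/c2ccc(OCOC)cc2)oc1=O
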